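Molar, not mol%, is the unit I read the initiator in here.

| setting | Saturday's | Wednesday's | Sunday's | flask |
|---|---|---|---|---|
| solid monomer | 0.49 M | 2 M | 0.99 M | 0.99 M |
| transfer agent | 0.297 M | 0.297 M | 0.297 M | 0.297 M |
| initiator | 4.9 mol% | 4.9 mol% | 9.8 mol% | 4.9 mol% |
| remark | run made earlier | run made earlier | run made earlier |  |
| time |  |  |  | 3.0 h |

| run | time / min | monomer in chains / % | free monomer / % |
|---|---|---|---|
| Saturday's | 15.0 | 10.3 | 86.2 |
| Saturday's | 40.0 | 43.6 | 49.5 |
| Saturday's | 80.0 | 69.9 | 19.7 |
| Saturday's | 120 | 81.1 | 9.5 |
| Wednesday's | 15.0 | 9.0 | 24.5 |
| Wednesday's | 40.0 | 50.1 | 24.6 |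
| Wednesday's | 80.0 | 91.9 | 3.7 |
| Wednesday's | 120 | 94.6 | 0 |
| Sunday's | 8.00 | 4.1 | 42.7 |
| Sunday's | 20.0 | 33.0 | 51.0 |
| Sunday's | 50.0 | 86.6 | 8.4 |
| Sunday's | 120 | 94.3 | 0 |

(standard deviation of a reading: 0.5 percentage points)

1. monomer in chains at 3.0 h, in percent of the solid monomer charged
2. concentration of free monomer in solution at 3.0 h, in percent of saturation

- percentages count the solid monomer that a species holds: one self-condensation product counts as two
- solid, in amounts per volume of the solution: solid monomer
- steps that have been proposed: free monomer + initiator -> living end + monomer in chains; free monomer + living end -> monomer in chains + living end; living end + transfer agent -> dead chain; solid monomer <-> free monomer; 2 living end <-> resting dimer; 2 free monomer -> self-condensation product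
- at the start none of the solid monomer is in solution

1. At the last reading, I take the solid monomer as dissolved and call what stands in neither chains nor solution the lost share: 5.70% in Sunday's run, 5.40% in Wednesday's, 9.40% in Saturday's.

2. If the proposed steps go as written, self-condensation runs as [free monomer]² and growth as [free monomer][living end]. Their ratio, a selectivity factor, goes as [free monomer]/[living end], so I expect more initiator to mean less loss.

3. Saturday's and Wednesday's runs share a loading of 4.9 mol%, yet Saturday's loses more. Wednesday's charged [initiator] of 0.0980 M and Sunday's of 0.0970 M are alike, and so are their losses.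

4. The loss exponent, the logarithmic fall of lost share with charged [initiator] at the same charged [transfer agent], reads from Saturday's 0.0240 M and Sunday's run: 0.358. These two runs differ in solid monomer as well, so this is a reading across both changes. Saturday's run still holds 9.5% free monomer at its last reading, so its loss may yet grow.

5. This flask has charged [initiator] 0.0485 M, half of Sunday's. The exponent gives a loss of 7.31%, so I commit to about 92.7% in chains.

6. The forecast says 92% in chains and 1.6% of saturation: “The mass deficit fits self-condensation”.

7. The flask gives 91.6% in chains and 0.262% of saturation.

    free monomer + initiator → living end + monomer in chains (k = 0.100 L mol⁻¹ min⁻¹)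
    free monomer + living end → monomer in chains + living end, rate k2*[living end]*[free monomer] (k = 1.80 L mol⁻¹ min⁻¹)
    living end + transfer agent → dead chain (kL = 0.0270 L mol⁻¹ min⁻¹)
    solid monomer ⇌ free monomer, rate k4*(cs4 - [free monomer]) while solid is left; crystals form when [free monomer] > cs4 (solubility = 0.820 M, k = 0.100 min⁻¹)
    2 living end ⇌ resting dimer, settled at all times (K = 11.0 L mol⁻¹)
    2 free monomer → self-condensation product (k = 0.00400 L mol⁻¹ min⁻¹)

The flask holds 91.6% in chains, against my 92.7%, so 8.40% of the charge stands outside chains. Self-condensation is the main reason for that shortfall: the same flask without that step puts 99.8% in chains, against 91.6%. This is the step of the forecast that carried the weight. Going down in initiator, this flask's share in chains has moved by 5 points at 2.9 mol%.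

At 20 mol% of initiator, charged [initiator] is 0.198 M. The exponent 0.358 then gives a loss of 4.41%, so about 95.6% in chains; that neighbour flask computes to 96.9%.

The runs were computed for substances that don't exist; scatter was added.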